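## Retrosynthetic overview

1. The target is an open chain, so no ring is built; the only ring on the way is the oxirane that carries C16 from (R)-epichlorohydrin.
2. C3–C4 (last): Ir-catalysed allylation of the C4 primary alcohol. C6–C7: Ni–H hydroalkylation of the C7=C8 alkene with (S)-3-bromo-2-methylpropan-1-ol, which brings C4–C6 and the C5 centre.
3. C9–C10: asymmetric allylboration of the C10 aldehyde (sets C10).
4. Key bond C11–C12: Ni–H-catalysed enantioselective radical hydroalkylation of N-phenylacrylamide with the unprotected C12 iodide; it creates C11 under catalyst control.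
5. C17–C18: Ni-catalysed reductive radical coupling of the C16–C17 epoxide with (Z)-BnC(Br)=CHCl (from BnC≡CCl by anti-HBr addition). C14–C15: Cu-catalysed opening of (R)-epichlorohydrin by the Grignard reagent of the same bromo alcohol.

Carbon numbers C1–C19 follow the target chain from the vinyl end (C1=C2) to the CHCl carbon (C19).

Assumption: where a reagent or ligand antipode controls a new stereocentre (steps 7, 9, 11 and the fallbacks), the antipode named is the one expected to give the drawn configuration; the other antipode gives the epimer. Operations run in one flask without isolation count as one step.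

## Route

Step 1
Reactants: 1 cis-1,2-dichloroethene; 2 benzyl bromide
Product: 4 (3-chloroprop-2-yn-1-yl)benzene, via chloroethynyllithium 3 (not isolated)
Conditions: MeLi (2.1 equiv), Et2O, 0 °C → rt; then 2, THF/DMPU, −78 °C → rt
Reagents that add atoms: none
Why: Double base treatment of cis-dichloroethene (anti-dehydrochlorination, then deprotonation) gives chloroethynyllithium, which is alkylated by the benzylic bromide in an SN2 acetylide alkylation to give the 1-chloroalkyne directly.

Step 2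
Reactants: 4 (3-chloroprop-2-yn-1-yl)benzene
Product: 5 [(2Z)-2-bromo-3-chloroprop-2-en-1-yl]benzene (Br and Cl cis)
Conditions: Pd(OAc)2 (5 mol%), LiBr (2 equiv), AcOH, 25 °C
Reagents that add atoms: lithium bromide, [Li+].[Br-]
Why: Palladium-catalysed anti-hydrobromination of a 1-haloalkyne (trans-bromopalladation with bromide on the benzyl-bearing carbon, then protonolysis) gives the (Z)-1,2-dihaloalkene, so the olefin geometry of the target is fixed here.

Step 3
Reactants: 6 (S)-3-bromo-2-methylpropan-1-ol; 7 (R)-epichlorohydrin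
Product: 10 (2R)-2-methyl-4-[(2R)-oxiran-2-yl]butan-1-ol, via dimagnesium reagent 8 (not isolated), via chlorohydrin diol 9 (not isolated)
Conditions: i-PrMgCl (1.0 equiv), THF, −20 °C; Mg turnings, reflux; CuI (10 mol%), 7, −40 → 0 °C; then MeOH, K2CO3, 0 °C → rt
Reagents that add atoms: none
Why: Normant-type alkoxide-masked Grignard formation, CuI-catalysed SN2 opening of the epoxide at its CH2 terminus and Williamson re-closure of the chlorohydrin join C14–C15 without touching a stereocentre, so C13 comes from 6 and C16 from 7.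

Step 4
Reactants: 10 (2R)-2-methyl-4-[(2R)-oxiran-2-yl]butan-1-ol; 5 [(2Z)-2-bromo-3-chloroprop-2-en-1-yl]benzene
Product: 12 (2R,5R,7Z)-7-benzyl-8-chloro-2-methyloct-7-ene-1,5-diol, via iodohydrin 11 (not isolated)
Conditions: NiCl2·glyme (10 mol%), 2,2'-bipyridine (10 mol%), NaI (25 mol%), Et3N·HCl (1 equiv), Mn powder (2 equiv), DMPU, 25 °C
Reagents that add atoms: none
Why: Ni/iodide co-catalysed reductive cross-electrophile coupling of an epoxide with an alkenyl bromide: iodide opens the oxirane at C17, the β-hydroxyalkyl radical from the iodohydrin is captured by the alkenyl–nickel formed by oxidative addition into C–Br (C–Cl is left), and reductive elimination forms C17–C18 with retention of the olefin geometry and of C16.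

Step 5
Reactants: 12 (2R,5R,7Z)-7-benzyl-8-chloro-2-methyloct-7-ene-1,5-diol
Product: 13 (1Z,4R,7R)-2-benzyl-1-chloro-8-iodo-7-methyloct-1-en-4-ol
Conditions: PPh3, I2, imidazole, CH2Cl2, 0 °C
Reagents that add atoms: iodine, II
Why: Appel-type iodination is selective for the unhindered primary alcohol over the secondary C16–OH at 0 °C and touches no stereocentre.

Step 6
Reactants: 14 acryloyl chloride; 15 aniline
Product: 16 N-phenylprop-2-enamide (N-phenylacrylamide)
Conditions: Et3N, CH2Cl2, 0 °C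
Reagents that add atoms: none
Why: Simple N-acylation of aniline gives the N-aryl acrylamide that serves as the C10–C11 (plus methyl) unit.

Step 7 (key step)
Reactants: 13 (1Z,4R,7R)-2-benzyl-1-chloro-8-iodo-7-methyloct-1-en-4-ol; 16 N-phenylacrylamide
Product: 17 (2R,4R,7R,9Z)-9-benzyl-10-chloro-7-hydroxy-2,4-dimethyl-N-phenyldec-9-enamide
Conditions: NiBr2·glyme (10 mol%), (S,S)-Ph-BOX [2,2'-(propane-2,2-diyl)bis((4S)-4-phenyl-4,5-dihydrooxazole)] (12 mol%), (EtO)2MeSiH (2.5 equiv), KF (2.5 equiv), DMA/t-BuOH, 25 °C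
Reagents that add atoms: none
Why: Ni–H-catalysed enantioselective reductive hydroalkylation of an acrylamide: Ni–H adds to give the α-nickelated propionamide, the primary alkyl radical released from 13 by halogen abstraction is captured at nickel, and C11–C12 reductive elimination inside the chiral bis(oxazoline) pocket sets C11 (R) by catalyst control, while the mild silane/fluoride medium leaves the free C16–OH and the chloroalkene alone.

Step 8
Reactants: 17 (2R,4R,7R,9Z)-9-benzyl-10-chloro-7-hydroxy-2,4-dimethyl-N-phenyldec-9-enamide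
Product: 19 (2R,4R,7R,9Z)-9-benzyl-10-chloro-7-hydroxy-2,4-dimethyldec-9-enal, via N-phenyl imine 18 (not isolated)
Conditions: Cp2Zr(H)Cl (3.5 equiv), THF, 25 °C; then H2O, SiO2, 0 °C; crude aldehyde used at once
Reagents that add atoms: water, O
Why: Amide-to-aldehyde reduction by hydrozirconation: after the N–H and O–H are deprotonated, one Zr–H adds to the amidate to give the N-aryl aldimine, which water cleaves to the aldehyde; the trisubstituted chloroalkene is too hindered to be hydrozirconated and C11 is kept by cold hydrolysis and immediate use.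

Step 9
Reactants: 19 (2R,4R,7R,9Z)-9-benzyl-10-chloro-7-hydroxy-2,4-dimethyldec-9-enal; 20 allylmagnesium bromide
Product: 23 (1Z,4R,7R,9R,10R)-2-benzyl-1-chloro-7,9-dimethyltrideca-1,12-diene-4,10-diol, via allylborane 21 (not isolated), via O-borinate ester 22 (not isolated)
Conditions: (+)-Ipc2BOMe (2.6 equiv), 20 (2.5 equiv), Et2O, 0 °C → rt; 19, −78 °C; then NaOH, H2O2, 0 °C → rt
Reagents that add atoms: none
Why: Brown asymmetric allylboration through a closed chair transition state: the reagent derived from (−)-α-pinene delivers allyl to the Re face of the aldehyde, which is also the Felkin face of the (R)-α-methyl aldehyde, giving the 10R,11R (syn) homoallylic alcohol.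

Step 10
Reactants: 23 (1Z,4R,7R,9R,10R)-2-benzyl-1-chloro-7,9-dimethyltrideca-1,12-diene-4,10-diol; 6 (S)-3-bromo-2-methylpropan-1-ol
Product: 24 (2R,7R,8R,10R,13R,15Z)-15-benzyl-16-chloro-2,8,10-trimethylhexadec-15-ene-1,7,13-triol
Conditions: NiBr2·diglyme (10 mol%), 4,4'-di-tert-butyl-2,2'-bipyridine (12 mol%), NaI (0.5 equiv), (EtO)2MeSiH (2.5 equiv), Na2CO3 (2 equiv), DMA, 25 °C
Reagents that add atoms: none
Why: Ni–H-catalysed anti-Markovnikov reductive hydroalkylation of a terminal alkene with a primary alkyl halide (iodide formed in situ): Ni–H adds to the terminal olefin, the primary radical from 6 is captured at nickel and C6–C7 forms by reductive elimination; C5 is β to the radical carbon and is untouched, and the free hydroxyls and the trisubstituted chloroalkene do not react.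

Step 11
Reactants: 24 (2R,7R,8R,10R,13R,15Z)-15-benzyl-16-chloro-2,8,10-trimethylhexadec-15-ene-1,7,13-triol; 25 allyl acetate
Product: 26 (1Z,4R,7R,9R,10R,15R,16R)-2-benzyl-1-chloro-7,9,15-trimethylnonadeca-1,18-diene-4,10,16-triol (target)
Conditions: [Ir(cod)Cl]2 (2.5 mol%), (R)-SEGPHOS (5 mol%), 4-chloro-3-nitrobenzoic acid (10 mol%), Cs2CO3 (20 mol%), 25 (5 equiv), THF, 100 °C
Reagents that add atoms: none
Why: Krische iridium-catalysed transfer-hydrogenative allylation from the alcohol oxidation level: only the primary alcohol is dehydrogenated, the transient α-methyl aldehyde is allylated at once by the chiral allyl–iridium (no epimerisation at C5), and the (R)-ligand sets C4 (R), syn to the C5 methyl.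

## Compound list

1 | cis-1,2-dichloroethene | Cl/C=C\Cl | starting material
2 | benzyl bromide | BrCc1ccccc1 | starting material
3 | chloroethynyllithium | [Li]C#CCl | intermediate
4 | (3-chloroprop-2-yn-1-yl)benzene | ClC#CCc1ccccc1 | intermediate
5 | [(2Z)-2-bromo-3-chloroprop-2-en-1-yl]benzene | Br/C(=C\Cl)Cc1ccccc1 | intermediate
6 | (S)-3-bromo-2-methylpropan-1-ol | OC[C@H](C)CBr | starting material
7 | (R)-epichlorohydrin, (2R)-2-(chloromethyl)oxirane | ClC[C@H]1CO1 | starting material
8 | [(2S)-3-(bromomagnesio)-2-methylpropoxy]magnesium chloride | Cl[Mg]OC[C@H](C)C[Mg]Br | intermediate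
9 | (2R,5R)-6-chloro-2-methylhexane-1,5-diol | OC[C@H](C)CC[C@@H](O)CCl | intermediate
10 | (2R)-2-methyl-4-[(2R)-oxiran-2-yl]butan-1-ol | OC[C@H](C)CC[C@@H]1CO1 | intermediate
11 | (2R,5R)-6-iodo-2-methylhexane-1,5-diol | OC[C@H](C)CC[C@@H](O)CI | intermediate
12 | (2R,5R,7Z)-7-benzyl-8-chloro-2-methyloct-7-ene-1,5-diol | OC[C@H](C)CC[C@@H](O)C/C(=C\Cl)Cc1ccccc1 | intermediate
13 | (1Z,4R,7R)-2-benzyl-1-chloro-8-iodo-7-methyloct-1-en-4-ol | IC[C@H](C)CC[C@@H](O)C/C(=C\Cl)Cc1ccccc1 | intermediate
14 | acryloyl chloride | C=CC(=O)Cl | starting material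
15 | aniline | Nc1ccccc1 | starting material
16 | N-phenylprop-2-enamide | C=CC(=O)Nc1ccccc1 | intermediate
17 | (2R,4R,7R,9Z)-9-benzyl-10-chloro-7-hydroxy-2,4-dimethyl-N-phenyldec-9-enamide | O=C(Nc1ccccc1)[C@H](C)C[C@H](C)CC[C@@H](O)C/C(=C\Cl)Cc1ccccc1 | intermediate
18 | (1Z,4R,7R,9R)-2-benzyl-1-chloro-7,9-dimethyl-10-[(E)-phenylimino]dec-1-en-4-ol | c1ccccc1/N=C/[C@H](C)C[C@H](C)CC[C@@H](O)C/C(=C\Cl)Cc1ccccc1 | intermediate
19 | (2R,4R,7R,9Z)-9-benzyl-10-chloro-7-hydroxy-2,4-dimethyldec-9-enal | O=C[C@H](C)C[C@H](C)CC[C@@H](O)C/C(=C\Cl)Cc1ccccc1 | intermediate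
20 | allylmagnesium bromide | C=CC[Mg]Br | starting material
21 | (+)-B-allyldiisopinocampheylborane (isopinocampheyl groups from (−)-α-pinene) | C=CCB([C@H]1C[C@H]2C[C@@H]([C@@H]1C)C2(C)C)[C@H]1C[C@H]2C[C@@H]([C@@H]1C)C2(C)C | intermediate
22 | C10 O-(diisopinocampheylboryl) ester of 23 | C=CC[C@@H](OB([C@H]1C[C@H]2C[C@@H]([C@@H]1C)C2(C)C)[C@H]1C[C@H]2C[C@@H]([C@@H]1C)C2(C)C)[C@H](C)C[C@H](C)CC[C@@H](O)C/C(=C\Cl)Cc1ccccc1 | intermediate
23 | (1Z,4R,7R,9R,10R)-2-benzyl-1-chloro-7,9-dimethyltrideca-1,12-diene-4,10-diol | C=CC[C@@H](O)[C@H](C)C[C@H](C)CC[C@@H](O)C/C(=C\Cl)Cc1ccccc1 | intermediate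
24 | (2R,7R,8R,10R,13R,15Z)-15-benzyl-16-chloro-2,8,10-trimethylhexadec-15-ene-1,7,13-triol | OC[C@H](C)CCCC[C@@H](O)[C@H](C)C[C@H](C)CC[C@@H](O)C/C(=C\Cl)Cc1ccccc1 | intermediate
25 | allyl acetate | C=CCOC(C)=O | starting material
26 | (1Z,4R,7R,9R,10R,15R,16R)-2-benzyl-1-chloro-7,9,15-trimethylnonadeca-1,18-diene-4,10,16-triol | C=CC[C@@H](O)[C@H](C)CCCC[C@@H](O)[C@H](C)C[C@H](C)CC[C@@H](O)C/C(=C\Cl)Cc1ccccc1 | target

## Step count

Total steps: 11. Longest linear sequence: 9 (steps 1, 2, 4, 5, 7, 8, 9, 10, 11). No protecting group is used.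

## Steps most likely to fail, with fallbacks

Step 7. The Ni–H coupling has to work on a β-branched iodide that carries a free δ-hydroxyl, which can close to a tetrahydropyran under base, and catalyst control has to override the C13 centre. The fallback sets out from 13 and returns at 23. Silylation of the C16 hydroxyl (t-BuMe2SiCl, imidazole) gives tert-butyl{[(1Z,4R,7R)-2-benzyl-1-chloro-8-iodo-7-methyloct-1-en-4-yl]oxy}dimethylsilane F1. Zinc insertion (Zn dust, DMA) gives the alkylzinc iodide F2. F2 is coupled with racemic N-benzyl-2-bromo-N-phenylpropanamide F3 (made from 2-bromopropanoyl bromide and N-benzylaniline) under NiCl2·glyme/(S)-i-Pr-Pybox in an enantioconvergent Negishi coupling, in which C11–C12 still forms by capture of an α-amido radical at nickel, to give the tertiary anilide F4. LiAlH4 cleaves F4 to the primary alcohol F5, Ir-catalysed allylation under the conditions of step 11 gives the silyl-protected homoallylic alcohol F6, and Bu4NF gives 23.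

Step 8. A secondary anilide is a sluggish substrate for Cp2Zr(H)Cl, and the N-aryl aldimine and the α-methyl aldehyde can both epimerise at C11. The fallback sets out from 17 and returns at 23 without ever forming the aldehyde. Et3SiCl/imidazole gives the triethylsilyl ether of the anilide F7. Boc2O/DMAP gives the N-Boc anilide F8. NaBH4 in EtOH cleaves the activated imide to the primary alcohol F9. Ir-catalysed allylation from the alcohol level (conditions of step 11) gives the C10 carbinol F10, and Bu4NF removes the silyl group to give 23.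

Step 4. The alkenyl–nickel intermediate carries a cis β-chlorine and could lose it to give the alkyne, nickel could also insert into C–Cl, and the epoxy alcohol may cyclise. The fallback sets out from 5 and 10 and returns at 12 by a polar epoxide opening. Br/Li exchange on 5 (t-BuLi, Et2O, −100 °C; lithium sits cis to chlorine, so anti-elimination is not available) gives the alkenyllithium F11. MgBr2·OEt2 converts it into the alkenylmagnesium bromide F12. Epoxy alcohol 10 is deprotonated with i-PrMgCl to its chloromagnesium alkoxide F13, and CuI-catalysed SN2 opening of F13 by F12 at C17 gives 12 after work-up.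

## Further compounds

F1 | step 7 | tert-butyl{[(1Z,4R,7R)-2-benzyl-1-chloro-8-iodo-7-methyloct-1-en-4-yl]oxy}dimethylsilane | IC[C@H](C)CC[C@@H](O[Si](C)(C)C(C)(C)C)C/C(=C\Cl)Cc1ccccc1
F2 | step 7 | alkylzinc iodide from F1 (C12–ZnI) | I[Zn]C[C@H](C)CC[C@@H](O[Si](C)(C)C(C)(C)C)C/C(=C\Cl)Cc1ccccc1
F3 | step 7 | racemic N-benzyl-2-bromo-N-phenylpropanamide | CC(Br)C(=O)N(Cc1ccccc1)c1ccccc1
F4 | step 7 | (2R,4R,7R,9Z)-N,9-dibenzyl-7-[(tert-butyldimethylsilyl)oxy]-10-chloro-2,4-dimethyl-N-phenyldec-9-enamide | O=C(N(Cc1ccccc1)c1ccccc1)[C@H](C)C[C@H](C)CC[C@@H](O[Si](C)(C)C(C)(C)C)C/C(=C\Cl)Cc1ccccc1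
F5 | step 7 | (2R,4R,7R,9Z)-9-benzyl-7-[(tert-butyldimethylsilyl)oxy]-10-chloro-2,4-dimethyldec-9-en-1-ol | OC[C@H](C)C[C@H](C)CC[C@@H](O[Si](C)(C)C(C)(C)C)C/C(=C\Cl)Cc1ccccc1
F6 | step 7 | (1Z,4R,7R,9R,10R)-2-benzyl-4-[(tert-butyldimethylsilyl)oxy]-1-chloro-7,9-dimethyltrideca-1,12-dien-10-ol | C=CC[C@@H](O)[C@H](C)C[C@H](C)CC[C@@H](O[Si](C)(C)C(C)(C)C)C/C(=C\Cl)Cc1ccccc1
F7 | step 8 | (2R,4R,7R,9Z)-9-benzyl-10-chloro-2,4-dimethyl-N-phenyl-7-[(triethylsilyl)oxy]dec-9-enamide | O=C(Nc1ccccc1)[C@H](C)C[C@H](C)CC[C@@H](O[Si](CC)(CC)CC)C/C(=C\Cl)Cc1ccccc1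
F8 | step 8 | tert-butyl N-phenyl-N-{(2R,4R,7R,9Z)-9-benzyl-10-chloro-2,4-dimethyl-7-[(triethylsilyl)oxy]dec-9-enoyl}carbamate | O=C(N(C(=O)OC(C)(C)C)c1ccccc1)[C@H](C)C[C@H](C)CC[C@@H](O[Si](CC)(CC)CC)C/C(=C\Cl)Cc1ccccc1
F9 | step 8 | (2R,4R,7R,9Z)-9-benzyl-10-chloro-2,4-dimethyl-7-[(triethylsilyl)oxy]dec-9-en-1-ol | OC[C@H](C)C[C@H](C)CC[C@@H](O[Si](CC)(CC)CC)C/C(=C\Cl)Cc1ccccc1
F10 | step 8 | (1Z,4R,7R,9R,10R)-2-benzyl-1-chloro-7,9-dimethyl-4-[(triethylsilyl)oxy]trideca-1,12-dien-10-ol | C=CC[C@@H](O)[C@H](C)C[C@H](C)CC[C@@H](O[Si](CC)(CC)CC)C/C(=C\Cl)Cc1ccccc1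
F11 | step 4 | [(1E)-1-benzyl-2-chloroethenyl]lithium | [Li]/C(=C\Cl)Cc1ccccc1
F12 | step 4 | [(1Z)-1-benzyl-2-chloroethenyl]magnesium bromide | Br[Mg]/C(=C\Cl)Cc1ccccc1
F13 | step 4 | chloromagnesium alkoxide of 10 | Cl[Mg]OC[C@H](C)CC[C@@H]1CO1
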